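**Plan**
1. Numbering is that of the octahydroindene core of the target 28: ring A is the cyclohexane (C3a, C4–C7, C7a), ring B the cyclopentane (C1–C3, C3a, C7a).
2. Retrosynthesis cuts the acetate and angelate C–O bonds, then C5–C6 of ring A (a homoallylic alcohol beside the C4 methylidene, a carbonyl-ene retron), then C3–C3a of ring B, then C7–C7a (nitro-Michael).
3. Enabling feature: C3a is allylic to the exocyclic C4=CH2 and C3 lies α to the oxygenated C2, so a C3 radical of a C2 ketone can add to a prenyl-type alkene whose substituted carbon becomes C4; oxidation of the adduct radical leaves an isopropenyl group that later supplies C5 and the methylidene carbon.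
4. Forward: open chain by enamine Michael addition (C7–C7a), ring B by oxidative radical cyclisation (C3–C3a), decoration of C1 and C2, ring A last by carbonyl-ene closure (C5–C6), then acetate and unmasking of the acetyl group.
5. Stereochemistry: C7 and C7a from the prolinol silyl ether catalyst; C3a from allylic strain in the radical closure; C1 from an anti aldol (also the thermodynamic position); C2 from hydride attack opposite the C1 and C3a substituents; C6 from the chair-like ene transition state.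
6. Helpers: the C6 carbon travels as nitromethyl and then dimethyl acetal, the acetyl group as a silyloxyethyl group, and C3 carries a removable allyl ester.

Key step: step 5

Remark: the (R)-configured prolinol silyl ether is assumed to give the (3S,4S) adduct by analogy with the usual course of such enamine additions to nitroalkenes (its antipode would be used if the sense proved opposite); (E)-3-methyl-1-nitrobut-1-ene is treated as a purchasable reagent.

**Step 1**
Reactants: 1 methyl 4-oxobutanoate; 2 (E)-3-methyl-1-nitrobut-1-ene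
Product: 3 methyl (3S,4S)-3-formyl-5-methyl-4-(nitromethyl)hexanoate
Conditions: (R)-2-[diphenyl(trimethylsilyloxy)methyl]pyrrolidine (10 mol%), 4-nitrophenol (10 mol%), toluene, 0 °C to rt
Reagents that add atoms: (E)-3-methyl-1-nitrobut-1-ene 2, CC(C)/C=C/[N+](=O)[O-]
Why: Diarylprolinol silyl ether-catalysed enamine Michael addition of an aldehyde to a nitroalkene: the anti-enamine, shielded on one face by the catalyst, adds through an acyclic synclinal transition state, which should give the syn adduct and so set C7a and C7 (relative and absolute configuration) in one step.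

**Step 2**
Reactants: 3 methyl (3S,4S)-3-formyl-5-methyl-4-(nitromethyl)hexanoate; 4 isopropyltriphenylphosphonium iodide
Product: 5 methyl (3R,4S)-5-methyl-3-(2-methylprop-1-en-1-yl)-4-(nitromethyl)hexanoate
Conditions: 4 (2.2 equiv), KN(SiMe3)2 (2.2 equiv), THF, 0 °C; then 3, −78 to 0 °C; aq. NH4Cl
Reagents that add atoms: isopropyltriphenylphosphonium iodide 4, CC(C)[P+](c1ccccc1)(c1ccccc1)c1ccccc1.[I-]
Why: Wittig olefination with the unstabilised isopropylidene ylide turns the aldehyde into the 2-methylprop-1-enyl group without creating a stereocentre; one equivalent of ylide is spent on the acidic nitromethyl group (regenerated on work-up) and the low temperature should keep the α-stereocentre intact.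

**Step 3**
Reactants: 5 methyl (3R,4S)-5-methyl-3-(2-methylprop-1-en-1-yl)-4-(nitromethyl)hexanoate; 6 methanol
Product: 8 methyl (3R,4S)-4-(dimethoxymethyl)-5-methyl-3-(2-methylprop-1-en-1-yl)hexanoate, via sodium nitronate 7 (not isolated)
Conditions: NaOMe (1.1 equiv), MeOH, 0 °C; then H2SO4, MeOH, −40 °C
Reagents that add atoms: methanol 6, CO
Why: Nef reaction run in acidic methanol: the nitronate is solvolysed to the aldehyde, which is trapped as its dimethyl acetal, so the future C6 carbonyl is protected against the enolate chemistry that follows; the adjacent stereocentre is not enolisable under these conditions.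

**Step 4**
Reactants: 8 methyl (3R,4S)-4-(dimethoxymethyl)-5-methyl-3-(2-methylprop-1-en-1-yl)hexanoate; 9 prop-2-en-1-yl acetate
Product: 10 prop-2-en-1-yl (5R,6S)-6-(dimethoxymethyl)-7-methyl-5-(2-methylprop-1-en-1-yl)-3-oxooctanoate
Conditions: 9 and LiN(i-Pr)2 (3.5 equiv each), THF, −78 °C; then 8, −78 to −20 °C; aq. NH4Cl
Reagents that add atoms: prop-2-en-1-yl acetate 9, CC(=O)OCC=C
Why: Crossed Claisen condensation of the lithium enolate of allyl acetate with the methyl ester gives the β-keto ester, which is protected from further attack as its enolate; no stereocentre is touched.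

**Step 5**
Reactants: 10 prop-2-en-1-yl (5R,6S)-6-(dimethoxymethyl)-7-methyl-5-(2-methylprop-1-en-1-yl)-3-oxooctanoate
Product: 11 prop-2-en-1-yl (1R,2S,3R)-3-[(2S)-1,1-dimethoxy-3-methylbutan-2-yl]-5-oxo-2-(prop-1-en-2-yl)cyclopentane-1-carboxylate
Conditions: Mn(OAc)3·2H2O (2.2 equiv), Cu(OAc)2·H2O (1 equiv), degassed MeOH, rt
Reagents that add atoms: none
Why: Mn(OAc)3 oxidises the manganese enolate of the β-keto ester to an electrophilic radical at C2 of the chain, which adds to the electron-rich trisubstituted alkene; the tertiary radical so formed is captured by Cu(OAc)2 and loses a methyl hydrogen by β-hydride elimination, so the isopropenyl group needed in step 12 arises in the same event. The closest known reaction type is the oxidative free-radical cyclisation of unsaturated β-keto esters with trivalent manganese and divalent copper. Ring B closes in the 5-exo-trig mode (C2 onto the alkene CH attached to C5), the 6-endo mode being blocked by the fully substituted distal alkene carbon. The new ring stereocentre C2 (later C3a) should be set trans to the side chain at C3 by allylic 1,3-strain: the allylic hydrogen eclipses the alkene because of its cis-methyl group, the tether attacks from its own face and the bulky acetal-bearing branch lies on the other; C1 (ester) is epimerisable, should settle trans and is removed in step 8. The step needs chemoselective oxidation, 5-exo over 6-endo closure and formation of the less substituted alkene, secured in turn by the single enolisable 1,3-dicarbonyl unit, the prenyl-type substitution of the acceptor and the copper-mediated elimination.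

**Step 6**
Reactants: 11 prop-2-en-1-yl (1R,2S,3R)-3-[(2S)-1,1-dimethoxy-3-methylbutan-2-yl]-5-oxo-2-(prop-1-en-2-yl)cyclopentane-1-carboxylate; 12 acetaldehyde
Product: 14 prop-2-en-1-yl (1R,2S,3R,4S)-3-[(2S)-1,1-dimethoxy-3-methylbutan-2-yl]-4-(1-hydroxyethyl)-5-oxo-2-(prop-1-en-2-yl)cyclopentane-1-carboxylate, via dilithium dianion 13 (not isolated)
Conditions: LiN(i-Pr)2 (2.3 equiv), THF, −78 to −20 °C; then MeCHO, −78 °C; aq. NH4Cl
Reagents that add atoms: acetaldehyde 12, CC=O
Why: γ-Aldol reaction of a β-keto ester dianion: the second, more reactive carbanion at C4 adds to acetaldehyde from the face opposite the neighbouring side chain, fixing the future C1 trans to it (also the thermodynamic arrangement); the carbinol centre forms as a mixture, which does not matter because it is oxidised in step 15.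

**Step 7**
Reactants: 14 prop-2-en-1-yl (1R,2S,3R,4S)-3-[(2S)-1,1-dimethoxy-3-methylbutan-2-yl]-4-(1-hydroxyethyl)-5-oxo-2-(prop-1-en-2-yl)cyclopentane-1-carboxylate; 15 tert-butyldimethylsilyl trifluoromethanesulfonate
Product: 16 prop-2-en-1-yl (1R,2S,3R,4S)-4-(1-{[tert-butyl(dimethyl)silyl]oxy}ethyl)-3-[(2S)-1,1-dimethoxy-3-methylbutan-2-yl]-5-oxo-2-(prop-1-en-2-yl)cyclopentane-1-carboxylate
Conditions: 15, 2,6-lutidine, CH2Cl2, −78 °C
Reagents that add atoms: tert-butyldimethylsilyl trifluoromethanesulfonate 15, CC(C)(C)[Si](C)(C)OS(=O)(=O)C(F)(F)F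
Why: Silyl ether formation at the secondary alcohol masks the future acetyl oxygen through the base, hydride and Lewis acid steps that follow.

**Step 8**
Reactants: 16 prop-2-en-1-yl (1R,2S,3R,4S)-4-(1-{[tert-butyl(dimethyl)silyl]oxy}ethyl)-3-[(2S)-1,1-dimethoxy-3-methylbutan-2-yl]-5-oxo-2-(prop-1-en-2-yl)cyclopentane-1-carboxylate
Product: 18 (2S,3R,4R)-2-(1-{[tert-butyl(dimethyl)silyl]oxy}ethyl)-3-[(2S)-1,1-dimethoxy-3-methylbutan-2-yl]-4-(prop-1-en-2-yl)cyclopentan-1-one, via β-keto acid 17 (not isolated)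
Conditions: Pd(PPh3)4 (5 mol%), morpholine, THF, rt to 45 °C
Reagents that add atoms: none
Why: Tsuji-type deallylation: zerovalent palladium ionises the allyl ester, morpholine takes up the allyl group and the β-keto acid decarboxylates under neutral conditions, so the activating ester should leave without β-elimination of the silyloxy group and with C2 still trans to the neighbouring side chain.

**Step 9**
Reactants: 18 (2S,3R,4R)-2-(1-{[tert-butyl(dimethyl)silyl]oxy}ethyl)-3-[(2S)-1,1-dimethoxy-3-methylbutan-2-yl]-4-(prop-1-en-2-yl)cyclopentan-1-one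
Product: 19 (1S,2R,3S,4R)-2-(1-{[tert-butyl(dimethyl)silyl]oxy}ethyl)-3-[(2S)-1,1-dimethoxy-3-methylbutan-2-yl]-4-(prop-1-en-2-yl)cyclopentan-1-ol
Conditions: Li[HB(s-Bu)3], THF, −78 °C; aq. NH4Cl
Reagents that add atoms: none
Why: Diastereoselective ketone reduction with a bulky trialkylborohydride: hydride should arrive on the face opposite the C2 silyloxyethyl and C4 isopropenyl groups, giving the alcohol cis to both (the C2 configuration of the target).

**Step 10**
Reactants: 19 (1S,2R,3S,4R)-2-(1-{[tert-butyl(dimethyl)silyl]oxy}ethyl)-3-[(2S)-1,1-dimethoxy-3-methylbutan-2-yl]-4-(prop-1-en-2-yl)cyclopentan-1-ol; 20 (2Z)-2-methylbut-2-enoic acid (angelic acid)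
Product: 21 (1S,2R,3S,4R)-2-(1-{[tert-butyl(dimethyl)silyl]oxy}ethyl)-3-[(2S)-1,1-dimethoxy-3-methylbutan-2-yl]-4-(prop-1-en-2-yl)cyclopentyl (2Z)-2-methylbut-2-enoate
Conditions: 20, 2,4,6-trichlorobenzoyl chloride, Et3N, toluene, rt; then 19, 75 °C
Reagents that add atoms: (2Z)-2-methylbut-2-enoic acid 20, C/C=C(/C)C(=O)O
Why: Yamaguchi esterification through the mixed 2,4,6-trichlorobenzoic anhydride, run without a nucleophilic amine catalyst so that the (Z)-configured angelate should not isomerise to the tiglate; the carbinol configuration is retained.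

**Step 11**
Reactants: 21 (1S,2R,3S,4R)-2-(1-{[tert-butyl(dimethyl)silyl]oxy}ethyl)-3-[(2S)-1,1-dimethoxy-3-methylbutan-2-yl]-4-(prop-1-en-2-yl)cyclopentyl (2Z)-2-methylbut-2-enoate; 22 water
Product: 23 (1S,2R,3S,4R)-2-(1-{[tert-butyl(dimethyl)silyl]oxy}ethyl)-3-[(2S)-3-methyl-1-oxobutan-2-yl]-4-(prop-1-en-2-yl)cyclopentyl (2Z)-2-methylbut-2-enoate
Conditions: pyridinium p-toluenesulfonate (cat.), acetone–H2O, 45 °C
Reagents that add atoms: water 22, O
Why: Mild acid-catalysed acetal hydrolysis frees the aldehyde while the secondary silyl ether, the ester and the isopropenyl group should survive; the α-stereocentre is used at once in step 12.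

**Step 12**
Reactants: 23 (1S,2R,3S,4R)-2-(1-{[tert-butyl(dimethyl)silyl]oxy}ethyl)-3-[(2S)-3-methyl-1-oxobutan-2-yl]-4-(prop-1-en-2-yl)cyclopentyl (2Z)-2-methylbut-2-enoate
Product: 24 (1R,2S,3aR,6R,7S,7aR)-1-(1-{[tert-butyl(dimethyl)silyl]oxy}ethyl)-6-hydroxy-4-methylidene-7-(propan-2-yl)octahydro-1H-inden-2-yl (2Z)-2-methylbut-2-enoate
Conditions: Me2AlCl (2.5 equiv), CH2Cl2, −78 to −40 °C; aq. KNaC4H4O6
Reagents that add atoms: none
Why: Lewis acid-promoted intramolecular carbonyl-ene reaction of the kind in which the ene unit is tethered through its central carbon: in the chair-like transition state the isopropyl group and both ring-fusion bonds are equatorial and the aluminium-bound oxygen is axial, because the hydrogen is handed over from the methyl group within a closed bicyclic array, which should give the trans-fused ring A, the exocyclic methylidene group and the axial C6 alcohol cis to the isopropyl group.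

**Step 13**
Reactants: 24 (1R,2S,3aR,6R,7S,7aR)-1-(1-{[tert-butyl(dimethyl)silyl]oxy}ethyl)-6-hydroxy-4-methylidene-7-(propan-2-yl)octahydro-1H-inden-2-yl (2Z)-2-methylbut-2-enoate; 25 acetic anhydride
Product: 26 (1R,2S,3aR,6R,7S,7aR)-6-(acetyloxy)-1-(1-{[tert-butyl(dimethyl)silyl]oxy}ethyl)-4-methylidene-7-(propan-2-yl)octahydro-1H-inden-2-yl (2Z)-2-methylbut-2-enoate
Conditions: Ac2O, 4-(dimethylamino)pyridine (cat.), pyridine, rt
Reagents that add atoms: acetic anhydride 25, CC(=O)OC(C)=O
Why: Acylation of the hindered axial alcohol with acetic anhydride under nucleophilic catalysis installs the C6 acetate with retention, at a stage where no base-sensitive β-acyloxy ketone is yet present.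

**Step 14**
Reactants: 26 (1R,2S,3aR,6R,7S,7aR)-6-(acetyloxy)-1-(1-{[tert-butyl(dimethyl)silyl]oxy}ethyl)-4-methylidene-7-(propan-2-yl)octahydro-1H-inden-2-yl (2Z)-2-methylbut-2-enoate
Product: 27 (1S,2S,3aR,6R,7S,7aR)-6-(acetyloxy)-1-(1-hydroxyethyl)-4-methylidene-7-(propan-2-yl)octahydro-1H-inden-2-yl (2Z)-2-methylbut-2-enoate
Conditions: HF·pyridine, THF–pyridine, 0 °C to rt
Reagents that add atoms: none
Why: Fluoride-mediated cleavage of the silyl ether under slightly acidic conditions, chosen to avoid base-induced acyl migration from the neighbouring angelate.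

**Step 15**
Reactants: 27 (1S,2S,3aR,6R,7S,7aR)-6-(acetyloxy)-1-(1-hydroxyethyl)-4-methylidene-7-(propan-2-yl)octahydro-1H-inden-2-yl (2Z)-2-methylbut-2-enoate
Product: 28 (1R,2S,3aR,6R,7S,7aR)-1-acetyl-6-(acetyloxy)-4-methylidene-7-(propan-2-yl)octahydro-1H-inden-2-yl (2Z)-2-methylbut-2-enoate
Conditions: Dess–Martin periodinane, NaHCO3, CH2Cl2, 0 °C to rt
Reagents that add atoms: none
Why: Dess–Martin oxidation of the secondary alcohol to the methyl ketone under buffered, non-basic conditions, so that the C1 stereocentre should not epimerise and the β-acyloxy ketone should not eliminate.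

**Compound list**
1 | methyl 4-oxobutanoate | COC(=O)CCC=O | starting material
2 | (E)-3-methyl-1-nitrobut-1-ene | CC(C)/C=C/[N+](=O)[O-] | starting material
3 | methyl (3S,4S)-3-formyl-5-methyl-4-(nitromethyl)hexanoate | O=[N+]([O-])C[C@@H](C(C)C)[C@@H](C=O)CC(=O)OC | intermediate
4 | isopropyltriphenylphosphonium iodide | CC(C)[P+](c1ccccc1)(c1ccccc1)c1ccccc1.[I-] | starting material
5 | methyl (3R,4S)-5-methyl-3-(2-methylprop-1-en-1-yl)-4-(nitromethyl)hexanoate | O=[N+]([O-])C[C@@H](C(C)C)[C@@H](C=C(C)C)CC(=O)OC | intermediate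
6 | methanol | CO | starting material
7 | sodium nitronate of 5 (sodium salt of the aci-nitro form) | [Na+].[O-][N+]([O-])=C[C@@H](C(C)C)[C@@H](C=C(C)C)CC(=O)OC | intermediate
8 | methyl (3R,4S)-4-(dimethoxymethyl)-5-methyl-3-(2-methylprop-1-en-1-yl)hexanoate | COC(OC)[C@@H](C(C)C)[C@@H](C=C(C)C)CC(=O)OC | intermediate
9 | prop-2-en-1-yl acetate (allyl acetate) | CC(=O)OCC=C | starting material
10 | prop-2-en-1-yl (5R,6S)-6-(dimethoxymethyl)-7-methyl-5-(2-methylprop-1-en-1-yl)-3-oxooctanoate | COC(OC)[C@@H](C(C)C)[C@@H](C=C(C)C)CC(=O)CC(=O)OCC=C | intermediate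
11 | prop-2-en-1-yl (1R,2S,3R)-3-[(2S)-1,1-dimethoxy-3-methylbutan-2-yl]-5-oxo-2-(prop-1-en-2-yl)cyclopentane-1-carboxylate | COC(OC)[C@@H](C(C)C)[C@@H]1CC(=O)[C@H](C(=O)OCC=C)[C@H]1C(C)=C | intermediate
12 | acetaldehyde | CC=O | starting material
13 | dilithium dianion of 11 (ester enolate at C1 and ketone enolate towards C4) | [Li+].[Li+].COC(OC)[C@@H](C(C)C)[C@@H]1C=C([O-])C(=C([O-])OCC=C)[C@H]1C(C)=C | intermediate
14 | prop-2-en-1-yl (1R,2S,3R,4S)-3-[(2S)-1,1-dimethoxy-3-methylbutan-2-yl]-4-(1-hydroxyethyl)-5-oxo-2-(prop-1-en-2-yl)cyclopentane-1-carboxylate (carbinol centre as a mixture) | COC(OC)[C@@H](C(C)C)[C@@H]1[C@@H](C(C)O)C(=O)[C@H](C(=O)OCC=C)[C@H]1C(C)=C | intermediate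
15 | tert-butyldimethylsilyl trifluoromethanesulfonate | CC(C)(C)[Si](C)(C)OS(=O)(=O)C(F)(F)F | starting material
16 | prop-2-en-1-yl (1R,2S,3R,4S)-4-(1-{[tert-butyl(dimethyl)silyl]oxy}ethyl)-3-[(2S)-1,1-dimethoxy-3-methylbutan-2-yl]-5-oxo-2-(prop-1-en-2-yl)cyclopentane-1-carboxylate | COC(OC)[C@@H](C(C)C)[C@@H]1[C@@H](C(C)O[Si](C)(C)C(C)(C)C)C(=O)[C@H](C(=O)OCC=C)[C@H]1C(C)=C | intermediate
17 | (1R,2S,3R,4S)-4-(1-{[tert-butyl(dimethyl)silyl]oxy}ethyl)-3-[(2S)-1,1-dimethoxy-3-methylbutan-2-yl]-5-oxo-2-(prop-1-en-2-yl)cyclopentane-1-carboxylic acid | COC(OC)[C@@H](C(C)C)[C@@H]1[C@@H](C(C)O[Si](C)(C)C(C)(C)C)C(=O)[C@H](C(=O)O)[C@H]1C(C)=C | intermediate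
18 | (2S,3R,4R)-2-(1-{[tert-butyl(dimethyl)silyl]oxy}ethyl)-3-[(2S)-1,1-dimethoxy-3-methylbutan-2-yl]-4-(prop-1-en-2-yl)cyclopentan-1-one | COC(OC)[C@@H](C(C)C)[C@@H]1[C@@H](C(C)O[Si](C)(C)C(C)(C)C)C(=O)C[C@H]1C(C)=C | intermediate
19 | (1S,2R,3S,4R)-2-(1-{[tert-butyl(dimethyl)silyl]oxy}ethyl)-3-[(2S)-1,1-dimethoxy-3-methylbutan-2-yl]-4-(prop-1-en-2-yl)cyclopentan-1-ol | COC(OC)[C@@H](C(C)C)[C@@H]1[C@@H](C(C)O[Si](C)(C)C(C)(C)C)[C@@H](O)C[C@H]1C(C)=C | intermediate
20 | (2Z)-2-methylbut-2-enoic acid (angelic acid) | C/C=C(/C)C(=O)O | starting material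
21 | (1S,2R,3S,4R)-2-(1-{[tert-butyl(dimethyl)silyl]oxy}ethyl)-3-[(2S)-1,1-dimethoxy-3-methylbutan-2-yl]-4-(prop-1-en-2-yl)cyclopentyl (2Z)-2-methylbut-2-enoate | COC(OC)[C@@H](C(C)C)[C@@H]1[C@@H](C(C)O[Si](C)(C)C(C)(C)C)[C@@H](OC(=O)/C(C)=C\C)C[C@H]1C(C)=C | intermediate
22 | water | O | starting material
23 | (1S,2R,3S,4R)-2-(1-{[tert-butyl(dimethyl)silyl]oxy}ethyl)-3-[(2S)-3-methyl-1-oxobutan-2-yl]-4-(prop-1-en-2-yl)cyclopentyl (2Z)-2-methylbut-2-enoate | O=C[C@@H](C(C)C)[C@@H]1[C@@H](C(C)O[Si](C)(C)C(C)(C)C)[C@@H](OC(=O)/C(C)=C\C)C[C@H]1C(C)=C | intermediate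
24 | (1R,2S,3aR,6R,7S,7aR)-1-(1-{[tert-butyl(dimethyl)silyl]oxy}ethyl)-6-hydroxy-4-methylidene-7-(propan-2-yl)octahydro-1H-inden-2-yl (2Z)-2-methylbut-2-enoate | C=C1C[C@@H](O)[C@@H](C(C)C)[C@@H]2[C@@H](C(C)O[Si](C)(C)C(C)(C)C)[C@@H](OC(=O)/C(C)=C\C)C[C@@H]12 | intermediate
25 | acetic anhydride | CC(=O)OC(C)=O | starting material
26 | (1R,2S,3aR,6R,7S,7aR)-6-(acetyloxy)-1-(1-{[tert-butyl(dimethyl)silyl]oxy}ethyl)-4-methylidene-7-(propan-2-yl)octahydro-1H-inden-2-yl (2Z)-2-methylbut-2-enoate | C=C1C[C@@H](OC(C)=O)[C@@H](C(C)C)[C@@H]2[C@@H](C(C)O[Si](C)(C)C(C)(C)C)[C@@H](OC(=O)/C(C)=C\C)C[C@@H]12 | intermediate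
27 | (1S,2S,3aR,6R,7S,7aR)-6-(acetyloxy)-1-(1-hydroxyethyl)-4-methylidene-7-(propan-2-yl)octahydro-1H-inden-2-yl (2Z)-2-methylbut-2-enoate | C=C1C[C@@H](OC(C)=O)[C@@H](C(C)C)[C@@H]2[C@@H](C(C)O)[C@@H](OC(=O)/C(C)=C\C)C[C@@H]12 | intermediate
28 | (1R,2S,3aR,6R,7S,7aR)-1-acetyl-6-(acetyloxy)-4-methylidene-7-(propan-2-yl)octahydro-1H-inden-2-yl (2Z)-2-methylbut-2-enoate | C=C1C[C@@H](OC(C)=O)[C@@H](C(C)C)[C@@H]2[C@@H](C(C)=O)[C@@H](OC(=O)/C(C)=C\C)C[C@@H]12 | target

**Summary**
Total step count: 15. Longest linear sequence: 15 steps (from 1).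

**Steps most likely to fail**

Step 5. The cyclised β-keto ester still carries an enolisable α-hydrogen and may be oxidised further; 6-endo closure or hydrogen abstraction by the tertiary radical may also compete. The fallback sets out from 8 and comes back at 11, closing ring B by a two-electron Tsuji–Trost alkylation instead. Allylic oxidation of 8 with SeO2 (cat.) and t-BuOOH should give the (E)-allylic alcohol methyl (3R,4S)-4-(dimethoxymethyl)-3-[(1E)-3-hydroxy-2-methylprop-1-en-1-yl]-5-methylhexanoate F1. Crossed Claisen condensation with the lithium enolate of methyl acetate should give methyl (5R,6S)-6-(dimethoxymethyl)-5-[(1E)-3-hydroxy-2-methylprop-1-en-1-yl]-7-methyl-3-oxooctanoate F2. Methyl chloroformate and pyridine convert it into the allylic carbonate methyl (5R,6S)-6-(dimethoxymethyl)-5-{(1E)-3-[(methoxycarbonyl)oxy]-2-methylprop-1-en-1-yl}-7-methyl-3-oxooctanoate F3. Pd(PPh3)4 in THF (zerovalent palladium) ionises the carbonate, and the β-keto ester carbon should attack the substituted allyl terminus in the 5-exo sense to give methyl (1R,2S,3R)-3-[(2S)-1,1-dimethoxy-3-methylbutan-2-yl]-5-oxo-2-(prop-1-en-2-yl)cyclopentane-1-carboxylate F4. Transesterification with allyl alcohol (toluene, reflux, cat. 4-(dimethylamino)pyridine) returns 11.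

Step 12. Facial selectivity at the aldehyde carbon may be poor (equatorial instead of axial alcohol), chloride may capture the cationic intermediate, or the angelate may isomerise under the Lewis acid. The fallback sets out from 23 and comes back at 26. The closure is run with the bulky MeAl(OC6H2-4-Br-2,6-t-Bu2)2, which favours an open transition state with equatorial oxygen and should give the C6 epimer (1R,2S,3aR,6S,7S,7aR)-1-(1-{[tert-butyl(dimethyl)silyl]oxy}ethyl)-6-hydroxy-4-methylidene-7-(propan-2-yl)octahydro-1H-inden-2-yl (2Z)-2-methylbut-2-enoate F5. A Mitsunobu reaction with acetic acid (PPh3, diisopropyl azodicarboxylate, THF) then inverts C6 and installs the acetate in one operation, giving 26.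

Step 3. Methanol may add to, or the double bond may migrate in, the trisubstituted alkene during the strongly acidic quench of the nitronate. The fallback sets out from 5 and comes back at 8. The nitronate (NaOMe, MeOH) is added to buffered aqueous TiCl3/NH4OAc (Nef variant with trivalent titanium), which should give the free aldehyde methyl (3R,4S)-4-formyl-5-methyl-3-(2-methylprop-1-en-1-yl)hexanoate F6 at near-neutral pH. Acetalisation with HC(OMe)3 and pyridinium p-toluenesulfonate in MeOH then gives 8.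

**Further compounds**
F1 | step 5 | methyl (3R,4S)-4-(dimethoxymethyl)-3-[(1E)-3-hydroxy-2-methylprop-1-en-1-yl]-5-methylhexanoate | COC(OC)[C@@H](C(C)C)[C@@H](/C=C(\C)CO)CC(=O)OC
F2 | step 5 | methyl (5R,6S)-6-(dimethoxymethyl)-5-[(1E)-3-hydroxy-2-methylprop-1-en-1-yl]-7-methyl-3-oxooctanoate | COC(OC)[C@@H](C(C)C)[C@@H](/C=C(\C)CO)CC(=O)CC(=O)OC
F3 | step 5 | methyl (5R,6S)-6-(dimethoxymethyl)-5-{(1E)-3-[(methoxycarbonyl)oxy]-2-methylprop-1-en-1-yl}-7-methyl-3-oxooctanoate | COC(OC)[C@@H](C(C)C)[C@@H](/C=C(\C)COC(=O)OC)CC(=O)CC(=O)OC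
F4 | step 5 | methyl (1R,2S,3R)-3-[(2S)-1,1-dimethoxy-3-methylbutan-2-yl]-5-oxo-2-(prop-1-en-2-yl)cyclopentane-1-carboxylate | COC(OC)[C@@H](C(C)C)[C@@H]1CC(=O)[C@H](C(=O)OC)[C@H]1C(C)=C
F5 | step 12 | (1R,2S,3aR,6S,7S,7aR)-1-(1-{[tert-butyl(dimethyl)silyl]oxy}ethyl)-6-hydroxy-4-methylidene-7-(propan-2-yl)octahydro-1H-inden-2-yl (2Z)-2-methylbut-2-enoate | C=C1C[C@H](O)[C@@H](C(C)C)[C@@H]2[C@@H](C(C)O[Si](C)(C)C(C)(C)C)[C@@H](OC(=O)/C(C)=C\C)C[C@@H]12
F6 | step 3 | methyl (3R,4S)-4-formyl-5-methyl-3-(2-methylprop-1-en-1-yl)hexanoate | O=C[C@@H](C(C)C)[C@@H](C=C(C)C)CC(=O)OC
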